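**Plan**

- Retrosynthesis: cut C4–C5 (Nozaki–Hiyama–Kishi ring closure of a C5 aldehyde onto a (Z)-C4 iodide), then C2–C3 (acyl–alkynyl coupling, then HI), the O8–tigloyl ester, then the lactone O–C6 and C11–C7 bonds together, and last C8–C9 (vinylogous aldol) and a temporary O8–C13 bond (oxa-Michael).
- Forward: sorbaldehyde gives the open chain with the 8-OH; O8 is tied through C13 to a malonate (C11, C12); one oxidative radical step closes a temporary tetrahydrofuran (O8–C8–C7–C11–C13) and the γ-lactone (C12–O–C6–C7–C11). The tetrahydrofuran is then reopened at O8–C13 to the α-methylene lactone and the 8-OH, which is tigloylated. The chain end becomes the (Z)-β-iodoenone, the propenyl group becomes the C5 aldehyde, and the ten-membered ring is closed last.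
- Enabling feature: O8 and C13 are joined through C8–C7–C11, so an O8–C13 bond (the intramolecular oxa-Michael adduct of the target's own methylene lactone) makes C11→C7 a 5-exo closure. C6 is allylic in the precursor (C5=C4' stands for the C5 aldehyde), so the cyclised radical is oxidised and trapped by the C12 carboxyl. O8–C13 lies β to C12=O and can be expelled again.
- Stereochemistry: C8 from a catalytic asymmetric vinylogous Mukaiyama aldol; C7 and C6 from C8 in the key step (chair 5-exo transition state, cis-fused convex-face lactonisation); C5 in the macrocyclisation. C1=C10 (E) comes from the aldol, C3=C4 (Z) from anti-hydroiodination, the tiglate from tiglic anhydride.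

Key step: step 5

Remark: locants C1–C13 are those of the germacranolide skeleton of the target (C6 carries the lactone oxygen, C7 is the ring-fusion carbon, C8 carries the tiglate, C11 is the α-carbon, C12 the lactone carbonyl, C13 the exocyclic methylene); C4' is the terminal CH of the propenyl handle on C5.

Step 1
Reactants: 1 di-tert-butyl malonate; 2 paraformaldehyde
Product: 3 di-tert-butyl 2-methylidenepropanedioate
Conditions: KOAc (cat.), Cu(OAc)2·H2O (cat.), AcOH, 90–100 °C; distillation
Reagents that add atoms: none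
Why: Knoevenagel-type condensation of the malonate with formaldehyde and dehydration gives the doubly activated methylene acceptor; no stereocentre is formed.

Step 2
Reactants: 4 tert-butyl 3-methylbut-2-enoate
Product: 5 tert-butyl[(1-tert-butoxy-3-methylbuta-1,3-dien-1-yl)oxy]dimethylsilane
Conditions: LiN(iPr)2, THF/DMPU, −78 °C; TBSCl, −78 °C to rt
Reagents that add atoms: tert-butyldimethylsilyl chloride, CC(C)(C)[Si](C)(C)Cl
Why: γ-deprotonation of the ester and O-silylation of the extended enolate give the silyl dienolate for the vinylogous aldol; no stereocentre is formed.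

Step 3
Reactants: 5 silyl dienolate; 6 (2E,4E)-hexa-2,4-dienal
Product: 7 tert-butyl (2E,5S,6E,8E)-5-hydroxy-3-methyldeca-2,6,8-trienoate
Conditions: SiCl4 (1.1 equiv), pentamethylene-linked bisphosphoramide of 2,2'-bis(methylamino)-1,1'-binaphthyl (5 mol%, the enantiomer that directs Si-face attack), iPr2NEt (cat.), CH2Cl2, −78 °C; aq NaHCO3
Reagents that add atoms: none
Why: Lewis-base-activated SiCl4 vinylogous Mukaiyama aldol addition, in which the phosphoramide-bound silicon cation activates the aldehyde, the dienolate attacks through its γ-carbon in an open transition state, the catalyst enantiomer fixes Si-face attack and hence the 8S carbinol (C5 of 7), and the s-trans dienolate should give the E-trisubstituted C1=C10 alkene.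

Step 4
Reactants: 7 hydroxy trienoate; 3 di-tert-butyl 2-methylidenepropanedioate
Product: 8 di-tert-butyl 2-({[(2E,5S,6E,8E)-1-tert-butoxy-3-methyl-1-oxodeca-2,6,8-trien-5-yl]oxy}methyl)propanedioate
Conditions: NaN(SiMe3)2 (1.0 equiv), THF, −78 °C; 3 (1.1 equiv), −78 °C; AcOH quench at −78 °C
Reagents that add atoms: none
Why: oxa-Michael addition of the sodium alkoxide of 7 to the highly electrophilic methylene of 3 gives a stabilised malonate enolate that is protonated, which installs O8–C13 without touching the C8 stereocentre.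

Step 5
Reactants: 8 malonate ether
Product: 9 tert-butyl (3R,3aR,4S,6aR)-4-[(2E)-4-tert-butoxy-2-methyl-4-oxobut-2-en-1-yl]-1-oxo-3-[(1E)-prop-1-en-1-yl]tetrahydro-1H,3H-furo[3,4-c]furan-6a(6H)-carboxylate
Conditions: Mn(OAc)3·2H2O (2.2 equiv), Cu(OAc)2·H2O (0.5 equiv), degassed AcOH/MeCN (1:3), 50 °C
Reagents that add atoms: none
Why: Manganese triacetate (trivalent manganese) oxidises the malonate C11–H of 8 to an electrophilic malonyl radical, which closes 5-exo-trig onto C7 of the electron-rich diene (ring O8–C8–C7–C11–C13) to give an allyl radical over C6–C5–C4'; divalent copper oxidises this to the allyl cation, which is captured at C6 by the carbonyl oxygen of the cis tert-butyl ester (5-exo closure of the γ-lactone, isobutene lost), so that C11–C7 and O–C6 form in one operation. The closest known reaction type is the manganese triacetate/copper diacetate oxidative free-radical cyclisation of unsaturated malonates terminated by lactonisation. C7 is set from C8 in the chair-like transition state of a 4-substituted hex-5-enyl radical with the C9 chain pseudo-equatorial, which should give the 4,5-trans tetrahydrofuran (C9 trans to C6). C11 can only be cis-fused (it is made trigonal again in step 7), and C6 is set in the lactonisation, where the cis-fused bicycle places the propenyl group on the convex face, trans to C8, which is the trans-6,7 lactone of the target. The step needs 5-exo attack at C7 instead of 6-endo attack or attack on the enoate, and cation capture by the ester instead of by acetate; the three-atom O8–C13 tether, the polarity match of the malonyl radical with the diene, and the carboxyl that is necessarily cis to the allyl unit on the quaternary C11 secure this.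

Step 6
Reactants: 9 bicyclic lactone diester
Product: 11 (2E)-3-methyl-4-[(3R,3aR,4S,6aS)-1-oxo-3-[(1E)-prop-1-en-1-yl]tetrahydro-1H,3H-furo[3,4-c]furan-4-yl]but-2-enoic acid, via diacid 10 (not isolated)
Conditions: TFA/CH2Cl2 (1:4), 0 °C to rt; evaporate; toluene, 110 °C
Reagents that add atoms: none
Why: acidolysis of both tert-butyl esters and thermal decarboxylation of the lactone malonic half-acid through the cyclic six-membered transition state, with the cis ring fusion forcing the new C11–H onto the convex face and C6, C7, C8 untouched.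

Step 7
Reactants: 11 bicyclic lactone acid
Product: 13 (2E,5S)-5-hydroxy-3-methyl-5-[(2R,3R)-4-methylidene-5-oxo-2-[(1E)-prop-1-en-1-yl]oxolan-3-yl]pent-2-enoic acid, via bis(trimethylsilyl) derivative 12 (not isolated)
Conditions: Me3SiOTf (3 equiv), Et3N (4 equiv), CH2Cl2, 0 °C to rt; aq citric acid, THF, 0 °C
Reagents that add atoms: none
Why: soft enolisation of the lactone to its silyl ketene acetal and silyl-triflate-assisted E1cB (retro-oxa-Michael) expulsion of O8 from C13, driven by O–Si bond formation, should unveil the C11=C13 methylene and, after mild hydrolysis of the silyl ether and silyl ester, the free 8-OH; C11 becomes trigonal and no other stereocentre is touched.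

Step 8
Reactants: 13 hydroxy acid; 14 (2E)-2-methylbut-2-enoic anhydride (tiglic anhydride)
Product: 16 (2E,5S)-3-methyl-5-{[(2E)-2-methylbut-2-enoyl]oxy}-5-[(2R,3R)-4-methylidene-5-oxo-2-[(1E)-prop-1-en-1-yl]oxolan-3-yl]pent-2-enoic acid, via mixed anhydride 15 (not isolated)
Conditions: 14 (3 equiv), Et3N, DMAP (0.2 equiv), CH2Cl2, 0 °C to rt; then aq NaHCO3/THF, rt
Reagents that add atoms: none
Why: DMAP-catalysed (Steglich-type) acylation of the hindered secondary 8-OH installs the tiglate with its E geometry unchanged, and the mixed anhydride formed at the C2 acid is hydrolysed selectively in the bicarbonate work-up.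

Step 9
Reactants: 16 tiglate acid; 17 tributyl(prop-1-yn-1-yl)stannane
Product: 19 (5E,8S)-6-methyl-8-[(2R,3R)-4-methylidene-5-oxo-2-[(1E)-prop-1-en-1-yl]oxolan-3-yl]-4-oxooct-5-en-2-yn-8-yl (2E)-2-methylbut-2-enoate, via acid chloride 18 (not isolated)
Conditions: 1-chloro-N,N,2-trimethylprop-1-en-1-amine, CH2Cl2, 0 °C to rt; then 17 (1.2 equiv), Pd(PPh3)4 (5 mol%), toluene, 50 °C
Reagents that add atoms: none
Why: neutral acid chloride formation followed by Stille acyl–alkynyl cross-coupling gives the ynone without amine base, so the E geometry of C1=C10 and the base-sensitive α-methylene lactone are not put at risk.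

Step 10
Reactants: 19 ynone
Product: 20 (1S,3E,6Z)-7-iodo-3-methyl-1-[(2R,3R)-4-methylidene-5-oxo-2-[(1E)-prop-1-en-1-yl]oxolan-3-yl]-5-oxoocta-3,6-dien-1-yl (2E)-2-methylbut-2-enoate
Conditions: NaI (3 equiv), AcOH, rt, dark
Reagents that add atoms: sodium iodide, [Na+].[I-]
Why: conjugate hydroiodination of the ynone, where kinetic anti-addition of HI should deliver the (Z)-β-iodoenone (iodine cis to the C2 carbonyl), the geometry required for C3=C4.

Step 11
Reactants: 20 iodoenone
Product: 21 (1S,3E,6Z)-1-[(2S,3R)-2-formyl-4-methylidene-5-oxooxolan-3-yl]-7-iodo-3-methyl-5-oxoocta-3,6-dien-1-yl (2E)-2-methylbut-2-enoate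
Conditions: O3, CH2Cl2/MeOH (4:1), −78 °C, Sudan Red 7B end-point; Me2S, −78 °C to rt; used crude
Reagents that add atoms: ozone, [O-][O+]=O
Why: chemoselective ozonolysis of the only non-conjugated alkene (the propenyl handle) in the presence of four electron-poor conjugated alkenes, with reductive work-up at low temperature so that the α-acyloxy aldehyde at C5 is released without epimerising C6.

Step 12
Reactants: 21 iodo aldehyde
Product: 22 molephantinin
Conditions: CrCl2 (15 equiv), NiCl2 (0.3 equiv), degassed DMSO/THF (3:1), rt, syringe-pump addition to 2 mM final concentration; aq NH4Cl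
Reagents that add atoms: none
Why: Nozaki–Hiyama–Kishi macrocyclisation, in which the (Z)-alkenylchromium formed with retention from the β-iodoenone adds to the C5 aldehyde to close the ten-membered ring; the C5 carbinol is set by the ring-closing geometry imposed by the trans-fused lactone and the Z alkene, which should expose the aldehyde face leading to the 5S alcohol syn to the C6 oxygen.

**Compound list**

1 | di-tert-butyl malonate | CC(C)(C)OC(=O)CC(=O)OC(C)(C)C | starting material
2 | paraformaldehyde (drawn as the formaldehyde unit) | C=O | starting material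
3 | di-tert-butyl 2-methylidenepropanedioate | C=C(C(=O)OC(C)(C)C)C(=O)OC(C)(C)C | intermediate
4 | tert-butyl 3-methylbut-2-enoate | CC(C)=CC(=O)OC(C)(C)C | starting material
5 | tert-butyl[(1-tert-butoxy-3-methylbuta-1,3-dien-1-yl)oxy]dimethylsilane | C=C(C)C=C(OC(C)(C)C)O[Si](C)(C)C(C)(C)C | intermediate
6 | (2E,4E)-hexa-2,4-dienal (sorbaldehyde) | C/C=C/C=C/C=O | starting material
7 | tert-butyl (2E,5S,6E,8E)-5-hydroxy-3-methyldeca-2,6,8-trienoate | C/C=C/C=C/[C@@H](O)C/C(C)=C/C(=O)OC(C)(C)C | intermediate
8 | di-tert-butyl 2-({[(2E,5S,6E,8E)-1-tert-butoxy-3-methyl-1-oxodeca-2,6,8-trien-5-yl]oxy}methyl)propanedioate | C/C=C/C=C/[C@@H](OCC(C(=O)OC(C)(C)C)C(=O)OC(C)(C)C)C/C(C)=C/C(=O)OC(C)(C)C | intermediate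
9 | tert-butyl (3R,3aR,4S,6aR)-4-[(2E)-4-tert-butoxy-2-methyl-4-oxobut-2-en-1-yl]-1-oxo-3-[(1E)-prop-1-en-1-yl]tetrahydro-1H,3H-furo[3,4-c]furan-6a(6H)-carboxylate | O=C1O[C@H](/C=C/C)[C@@H]2[C@@]1(C(=O)OC(C)(C)C)CO[C@H]2C/C(C)=C/C(=O)OC(C)(C)C | intermediate
10 | (3R,3aR,4S,6aS)-4-[(2E)-3-carboxy-2-methylprop-2-en-1-yl]-1-oxo-3-[(1E)-prop-1-en-1-yl]tetrahydro-1H,3H-furo[3,4-c]furan-6a(6H)-carboxylic acid | O=C1O[C@H](/C=C/C)[C@@H]2[C@@]1(C(=O)O)CO[C@H]2C/C(C)=C/C(=O)O | intermediate
11 | (2E)-3-methyl-4-[(3R,3aR,4S,6aS)-1-oxo-3-[(1E)-prop-1-en-1-yl]tetrahydro-1H,3H-furo[3,4-c]furan-4-yl]but-2-enoic acid | O=C1O[C@H](/C=C/C)[C@@H]2[C@H]1CO[C@H]2C/C(C)=C/C(=O)O | intermediate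
12 | trimethylsilyl (2E,5S)-3-methyl-5-[(2R,3S)-4-methylidene-5-oxo-2-[(1E)-prop-1-en-1-yl]oxolan-3-yl]-5-[(trimethylsilyl)oxy]pent-2-enoate | C=C1C(=O)O[C@H](/C=C/C)[C@H]1[C@@H](O[Si](C)(C)C)C/C(C)=C/C(=O)O[Si](C)(C)C | intermediate
13 | (2E,5S)-5-hydroxy-3-methyl-5-[(2R,3R)-4-methylidene-5-oxo-2-[(1E)-prop-1-en-1-yl]oxolan-3-yl]pent-2-enoic acid | C=C1C(=O)O[C@H](/C=C/C)[C@H]1[C@@H](O)C/C(C)=C/C(=O)O | intermediate
14 | (2E)-2-methylbut-2-enoic anhydride (tiglic anhydride) | C/C=C(\C)C(=O)OC(=O)/C(C)=C/C | starting material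
15 | mixed anhydride of 16 with (2E)-2-methylbut-2-enoic acid | C=C1C(=O)O[C@H](/C=C/C)[C@H]1[C@@H](OC(=O)/C(C)=C/C)C/C(C)=C/C(=O)OC(=O)/C(C)=C/C | intermediate
16 | (2E,5S)-3-methyl-5-{[(2E)-2-methylbut-2-enoyl]oxy}-5-[(2R,3R)-4-methylidene-5-oxo-2-[(1E)-prop-1-en-1-yl]oxolan-3-yl]pent-2-enoic acid | C=C1C(=O)O[C@H](/C=C/C)[C@H]1[C@@H](OC(=O)/C(C)=C/C)C/C(C)=C/C(=O)O | intermediate
17 | tributyl(prop-1-yn-1-yl)stannane | CC#C[Sn](CCCC)(CCCC)CCCC | starting material
18 | (2E,5S)-3-methyl-5-{[(2E)-2-methylbut-2-enoyl]oxy}-5-[(2R,3R)-4-methylidene-5-oxo-2-[(1E)-prop-1-en-1-yl]oxolan-3-yl]pent-2-enoyl chloride | C=C1C(=O)O[C@H](/C=C/C)[C@H]1[C@@H](OC(=O)/C(C)=C/C)C/C(C)=C/C(=O)Cl | intermediate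
19 | (5E,8S)-6-methyl-8-[(2R,3R)-4-methylidene-5-oxo-2-[(1E)-prop-1-en-1-yl]oxolan-3-yl]-4-oxooct-5-en-2-yn-8-yl (2E)-2-methylbut-2-enoate | C=C1C(=O)O[C@H](/C=C/C)[C@H]1[C@@H](OC(=O)/C(C)=C/C)C/C(C)=C/C(=O)C#CC | intermediate
20 | (1S,3E,6Z)-7-iodo-3-methyl-1-[(2R,3R)-4-methylidene-5-oxo-2-[(1E)-prop-1-en-1-yl]oxolan-3-yl]-5-oxoocta-3,6-dien-1-yl (2E)-2-methylbut-2-enoate | C=C1C(=O)O[C@H](/C=C/C)[C@H]1[C@@H](OC(=O)/C(C)=C/C)C/C(C)=C/C(=O)/C=C(/C)I | intermediate
21 | (1S,3E,6Z)-1-[(2S,3R)-2-formyl-4-methylidene-5-oxooxolan-3-yl]-7-iodo-3-methyl-5-oxoocta-3,6-dien-1-yl (2E)-2-methylbut-2-enoate | C=C1C(=O)O[C@H](C=O)[C@H]1[C@@H](OC(=O)/C(C)=C/C)C/C(C)=C/C(=O)/C=C(/C)I | intermediate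
22 | molephantinin | C=C1C(=O)O[C@H]2[C@H]1[C@@H](OC(=O)/C(C)=C/C)C/C(C)=C/C(=O)/C=C(/C)[C@@H]2O | target

**Step count and risks**

Total steps: 12. Longest linear sequence: 11 (steps 2 to 12, from 4).

Steps most likely to fail:

Step 5. The oxidative termination may be diverted: the allyl cation may be captured by acetate or lose a proton to a triene instead of closing the lactone, and the 5-exo closure may show lower facial selectivity at C7 than expected. Fallback, a bromine-atom-transfer cyclisation followed by a separate ionisation, from 8 back to 9: 8 is brominated at the malonate carbon (DBU, CBrCl3, CH2Cl2, 0 °C) to di-tert-butyl 2-bromo-2-({[(2E,5S,6E,8E)-1-tert-butoxy-3-methyl-1-oxodeca-2,6,8-trien-5-yl]oxy}methyl)propanedioate F1. Triethylborane/air-initiated atom-transfer 5-exo cyclisation in benzene at rt then gives the allylic bromide di-tert-butyl (4R,5S)-4-[(2E)-1-bromobut-2-en-1-yl]-5-[(2E)-4-tert-butoxy-2-methyl-4-oxobut-2-en-1-yl]oxolane-3,3-dicarboxylate F2 (bromide configuration open; the allylic regioisomer converges). AgOTf with 2,6-di-tert-butylpyridine in CH2Cl2 ionises the bromide, and the cis tert-butyl ester closes the lactone with loss of isobutene, returning to 9.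

Step 7. Soft enolisation of the lactone may be incomplete, the silyl triflate may ionise the allylic C6–O bond, or the freed 8-OH may re-add to C13 during work-up. Fallback, an acylative ether cleavage that installs the tiglate while opening the ring, from 11 to 16: tigloyl chloride and NaI in MeCN (tigloyl iodide formed in the flask, 0 °C to rt) acylate O8, and iodide opens the oxonium ion at the primary C13. After bicarbonate work-up, which hydrolyses the mixed anhydride at the C2 acid, this gives (2E,5S)-5-[(2R,3R,4R)-4-(iodomethyl)-5-oxo-2-[(1E)-prop-1-en-1-yl]oxolan-3-yl]-3-methyl-5-{[(2E)-2-methylbut-2-enoyl]oxy}pent-2-enoic acid F3. DBU in THF at 0 °C eliminates hydrogen iodide across C11–C13 and gives 16 directly, so step 8 is not needed.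

Step 12. Addition may occur to the wrong face of the C5 aldehyde, and ring closure competes with oligomerisation. Fallback, reagent-controlled reduction instead of substrate-controlled addition to set C5, from 21 to 22: the same ring closure is run without regard to C5 selectivity and gives the C5 epimer of the target, 5-epi-molephantinin F4, alone or mixed with 22. Oxidation of the allylic C5 alcohol with 1,1,1-triacetoxy-1,1-dihydro-1,2-benziodoxol-3(1H)-one in buffered CH2Cl2 gives the C5 ketone, 5-dehydromolephantinin F5. Corey–Bakshi–Shibata reduction (oxazaborolidine enantiomer chosen for hydride delivery to the face that gives 5S, catecholborane, −78 °C), which should attack the more electrophilic α-acyloxy ketone in preference to the C2 dienone, returns 22.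

**Further compounds**

F1 | step 5 | di-tert-butyl 2-bromo-2-({[(2E,5S,6E,8E)-1-tert-butoxy-3-methyl-1-oxodeca-2,6,8-trien-5-yl]oxy}methyl)propanedioate | C/C=C/C=C/[C@@H](OCC(Br)(C(=O)OC(C)(C)C)C(=O)OC(C)(C)C)C/C(C)=C/C(=O)OC(C)(C)C
F2 | step 5 | di-tert-butyl (4R,5S)-4-[(2E)-1-bromobut-2-en-1-yl]-5-[(2E)-4-tert-butoxy-2-methyl-4-oxobut-2-en-1-yl]oxolane-3,3-dicarboxylate | CC(C)(C)OC(=O)C1(C(=O)OC(C)(C)C)CO[C@@H](C/C(C)=C/C(=O)OC(C)(C)C)[C@@H]1C(Br)/C=C/C
F3 | step 7 | (2E,5S)-5-[(2R,3R,4R)-4-(iodomethyl)-5-oxo-2-[(1E)-prop-1-en-1-yl]oxolan-3-yl]-3-methyl-5-{[(2E)-2-methylbut-2-enoyl]oxy}pent-2-enoic acid | O=C1O[C@H](/C=C/C)[C@@H]([C@@H](OC(=O)/C(C)=C/C)C/C(C)=C/C(=O)O)[C@H]1CI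
F4 | step 12 | 5-epi-molephantinin | C=C1C(=O)O[C@H]2[C@H]1[C@@H](OC(=O)/C(C)=C/C)C/C(C)=C/C(=O)/C=C(/C)[C@H]2O
F5 | step 12 | 5-dehydromolephantinin (C5 ketone) | C=C1C(=O)O[C@H]2[C@H]1[C@@H](OC(=O)/C(C)=C/C)C/C(C)=C/C(=O)/C=C(/C)C2=O
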